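Take each plateau of left-handed product as a branching ratio: left-handed substrate is either captured by partner or lost another way.

| flask | left-handed substrate | right-handed substrate | partner | temperature | remark | time |
|---|---|---|---|---|---|---|
| east | 0.050 M | 0.050 M | 0.084 M | 46 °C | run made earlier |  |
| north-west | 0.050 M | 0.050 M | 0.19 M | 60 °C | run made earlier |  |
| south | 0.075 M | 0.075 M | 0.125 M | 46 °C | run made earlier |  |
| grey | 0.050 M | 0.050 M | 0.125 M | 40 °C |  | 8.0 d |
| red | 0.050 M | 0.050 M | 0.125 M | 65 °C |  | 8.0 d |
| amber | 0.050 M | 0.050 M | 0.125 M |  | at 40 °C until 40 h, from then on at 65 °C | 8.0 d |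

- east (time / d: left-handed product / %, left-handed substrate / %): 0.833: 12.6, 6.4; 2.50: 11.9, 0.6; 4.00: 10.4, 0; 6.00: 11.8, 0.3; 10.0: 11.2, 0.4
- north-west (time / d: left-handed product / %, left-handed substrate / %): 0.833: 19.8, 0.2; 1.67: 19.4, 0.1; 2.00: 19.5, 0; 3.00: 19.3, 0.1; 4.00: 19.2, 0
- south (time / d: left-handed product / %, left-handed substrate / %): 2.08: 15.2, 0.2; 4.00: 14.3, 0; 6.00: 14.9, 0; 8.00: 14.3, 0.2; 10.0: 14.6, 0.1

(readings scatter by 0.3 percentage points)

* the flask that comes out highest in amount of left-handed product, in percent of the left-handed substrate and right-handed substrate together charged, or "all alike" when all lie within 1.5 percentage points (grey / red / amber / all alike)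
* left-handed product at the end, in percent of the left-handed substrate and right-handed substrate together charged, grey
* left-handed product at the end, in percent of the left-handed substrate and right-handed substrate together charged, red
* left-handed product at the end, in percent of the left-handed substrate and right-handed substrate together charged, amber

- partner is single-handed; left-handed substrate and right-handed substrate are mirror images of each other, charged as a racemate, each of them at the stated concentration
- the handed part of partner does not stay in what it makes, so the products of the two hands are mirror images too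

1. Partner. I read plateaus of 11.3% in east, 14.7% in south and 19.4% in north-west. Both hands consume partner, so [partner] falls during a run, and I replaced that curve by its mean: the charge less the plateau times the substrate charged. Plateau over the uncaptured rest of the left-handed charge, divided by charged [partner], gave 3.49 M⁻¹ in east and 3.32 M⁻¹ in south. Divided by mean [partner], it gave 4.03 M⁻¹ and 4.03 M⁻¹, a smaller gap. I named their mean, 4.03 M⁻¹, the capture constant K̄: the plateau's branching ratio per unit of mean [partner].

2. Temperature. North-west, at 60 °C, read 3.73 M⁻¹, a little lower. Solving the same relation for the plateau, I reckoned 15.3% for grey with 4.03 M⁻¹ and 14.6% for red with 3.73 M⁻¹. That gap of 0.70 percentage points lies inside the margin.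

3. Time. East's left-handed substrate gave a lifetime of 0.405 d, so 8.0 d is far longer, which left room for a slower grey.

4. Switch. Amber stands at 40 °C until 40 h and then at 65 °C, the temperatures of grey and red, so I placed it between them.

5. The forecast said all alike, with 14.9% for grey, 14.6% for red and 14.8% for amber: “K therefore seems independent of substrate concentration and nearly independent of temperature”. My grey stood higher.

6. The flasks gave 16.5% for grey, 15.6% for red and 16.3% for amber: all alike. Moved from east towards grey one setting at a time, the answer went from 11.4% to 15.2% with partner, 12.3% with temperature and 11.4% with time.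

    partner + left-handed substrate → left-handed product (k = 0.249 M⁻¹ h⁻¹, Ea = 82.0 kJ mol⁻¹)
    achiral form → decomposed reagent (k = 0.0249 h⁻¹, Ea = 105 kJ mol⁻¹)
    partner + right-handed substrate → right-handed product (k = 0.0982 M⁻¹ h⁻¹, Ea = 76.0 kJ mol⁻¹)
    left-handed product ⇌ right-handed product (k = 0.0107 h⁻¹, Ea = 100 kJ mol⁻¹)
    right-handed substrate ⇌ achiral form (K = 0.164, k = 0.0432 h⁻¹, Ea = 112 kJ mol⁻¹, ΔH = −61.0 kJ mol⁻¹)
    achiral form → side product (k = 2.74 h⁻¹, Ea = 97.0 kJ mol⁻¹)
    left-handed substrate ⇌ achiral form (K = 0.164, k = 0.0432 h⁻¹, Ea = 112 kJ mol⁻¹, ΔH = −61.0 kJ mol⁻¹)
    (constants at 40 °C)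

7. Amber's end value gave K̄ = 4.46 M⁻¹, above the 4.03 M⁻¹ from east and south. Of the single steps, the one from achiral form to side product turned the answer most, though it is not the whole of the loss: without it left-handed product stood at 47.0% in red, against 15.6%, and at 40.4% in grey, against 16.5%. For a neighbour of amber with 0.050 M of partner, amber's K̄ gave 7.90%, and that neighbour came out at 8.01%.

(Readings and results come from a simulation with made-up constants; the scatter is artificial.)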